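**Assumptions**
- (S)-Tetrahydrofurfuryl alcohol is taken as a commercial chiral-pool material.
- In step 3 the ligand enantiomer that gives the 2,5-trans product is taken to be (S,S)-Ph-PyBox; if the facial sense is reversed, the (R,R) ligand is used.

**Retrosynthetic overview**
1. Enyne C(sp)–C(sp2) bond: Sonogashira coupling of a trans-2-ethynyl-THF ester with (1E,9E)-1-bromo-10-iododeca-1,9-diene (the iodide reacts, the bromide is kept).
2. THF C5–C(sp) bond and C5 stereocentre: proposed Cu-catalysed, ligand-controlled C5–H alkynylation of methyl 4-[(2R)-oxolan-2-yl]butanoate with TIPS-acetylene.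
3. That ester: Giese addition of the (S)-tetrahydrofurfuryl radical to methyl acrylate. The only ring (THF) comes intact from the chiral pool, so no ring is formed in the route.
4. Bromo-iodo-diene: 1-octyne + formaldehyde, alkyne zipper, then two hydrozirconation/halogenations separated by an Ohira–Bestmann homologation.

**Route**

Step 1
Reactants: 1, (S)-tetrahydrofurfuryl alcohol
Product: 2, (S)-2-(iodomethyl)oxolane
Conditions: I2, PPh3, imidazole, CH2Cl2, 0 °C → rt
Reagents that add atoms: iodine, II
Why: Appel-type iodination of a primary alcohol; substitution occurs at the exocyclic CH2, so the ring stereocentre is untouched.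

Step 2
Reactants: 2, (S)-2-(iodomethyl)oxolane; 3, methyl acrylate
Product: 4, methyl 4-[(2R)-oxolan-2-yl]butanoate
Conditions: (TMS)3SiH (1.2 equiv, slow addition), AIBN (cat.), methyl acrylate (5 equiv), PhMe, 80 °C
Reagents that add atoms: methyl acrylate (3), C=CC(=O)OC
Why: Giese radical conjugate addition; the primary β-alkoxyalkyl radical does not ring-open (unlike the corresponding organozinc or Grignard) and adds to the acrylate, and the stereocentre is not involved (the descriptor changes from S to R only through CIP priorities).

Step 3
Reactants: 4, methyl 4-[(2R)-oxolan-2-yl]butanoate; 5, ethynyltriisopropylsilane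
Product: 6, methyl 4-[(2R,5S)-5-[(triisopropylsilyl)ethynyl]oxolan-2-yl]butanoate (2,5-trans)
Conditions: Cu(MeCN)4PF6 (10 mol %), (S,S)-Ph-PyBox (12 mol %), NFSI (1.3 equiv), TIPS-acetylene (1.5 equiv), Li2CO3 (2 equiv), PhCl, 0 °C → rt
Reagents that add atoms: ethynyltriisopropylsilane (5), C#C[Si](C(C)C)(C(C)C)C(C)C
Why: Proposed new method: Cu(I)/NFSI gives the bulky, electrophilic imidyl radical •N(SO2Ph)2, which should abstract the hydridic, unhindered secondary C5–H rather than the hindered tertiary C2–H or the polarity-mismatched C–H next to the ester; Cu(II) oxidises the α-oxy radical to the oxocarbenium ion (the C5 sulfonimide N,O-acetal acts as a reversible reservoir), and the PyBox–Cu acetylide adds inside the chiral pocket, so the ligand, not the remote C2 substituent (which gives almost no inherent bias), selects the face and sets C5 trans to the side chain (5S), while C2 is never ionised in productive turnover and keeps its configuration; closest known reaction types are Cu/NFSI radical-relay asymmetric benzylic C–H alkynylation and cyanation, racemic Cu-catalysed oxidative coupling of THF (as solvent) with terminal alkynes, and Cu–PyBox enantioselective alkynylation of isochroman oxocarbenium ions.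

Step 4
Reactants: 6, methyl 4-[(2R,5S)-5-[(triisopropylsilyl)ethynyl]oxolan-2-yl]butanoate
Product: 7, methyl 4-[(2R,5S)-5-ethynyloxolan-2-yl]butanoate
Conditions: TBAF, AcOH (buffer), THF, 0 °C
Reagents that add atoms: none
Why: Fluoride-mediated C(sp)–Si cleavage; buffering protects the methyl ester and prevents propargyl–allenyl isomerisation, so both stereocentres are unchanged.

Step 5
Reactants: 8, 1-octyne; 9, formaldehyde (as paraformaldehyde)
Product: 10, non-2-yn-1-ol
Conditions: n-BuLi, THF, −78 °C; (CH2O)n, −78 °C → rt
Reagents that add atoms: formaldehyde (9), C=O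
Why: Addition of a lithium acetylide to formaldehyde (hydroxymethylation of a terminal alkyne).

Step 6
Reactants: 10, non-2-yn-1-ol
Product: 11, non-8-yn-1-ol
Conditions: KH, H2N(CH2)3NH2 (KAPA), 0 °C → rt; then H2O
Reagents that add atoms: none
Why: Alkyne zipper isomerisation; the triple bond migrates along the chain and is trapped irreversibly at the terminus as the acetylide.

Step 7
Reactants: 11, non-8-yn-1-ol
Product: 12, (E)-9-bromonon-8-en-1-ol
Conditions: Cp2Zr(H)Cl (2.3 equiv), THF, rt; then NBS, 0 °C
Reagents that add atoms: N-bromosuccinimide, O=C1CCC(=O)N1Br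
Why: Hydrozirconation (syn, anti-Markovnikov; the first equivalent is consumed by the OH) followed by bromodezirconation with retention gives only the E-vinyl bromide.

Step 8
Reactants: 12, (E)-9-bromonon-8-en-1-ol
Product: 13, (E)-9-bromonon-8-enal
Conditions: Dess–Martin periodinane, NaHCO3, CH2Cl2, 0 °C → rt
Reagents that add atoms: none
Why: Dess–Martin oxidation of a primary alcohol under neutral conditions that leave the vinyl bromide intact.

Step 9
Reactants: 13, (E)-9-bromonon-8-enal
Product: 14, (E)-1-bromodec-1-en-9-yne
Conditions: dimethyl (1-diazo-2-oxopropyl)phosphonate, K2CO3, MeOH, 0 °C → rt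
Reagents that add atoms: Ohira–Bestmann reagent, CC(=O)C(=[N+]=[N-])P(=O)(OC)OC
Why: Ohira–Bestmann (Seyferth–Gilbert) homologation of an unbranched aldehyde; K2CO3/MeOH is too mild to dehydrobrominate the E-vinyl bromide.

Step 10
Reactants: 14, (E)-1-bromodec-1-en-9-yne
Product: 15, (1E,9E)-1-bromo-10-iododeca-1,9-diene
Conditions: Cp2Zr(H)Cl (1.2 equiv), THF, rt; then I2, 0 °C
Reagents that add atoms: iodine, II
Why: Hydrozirconation/iodination; the terminal alkyne reacts far faster than the 1,2-disubstituted bromoalkene, and syn addition with retentive iodinolysis gives the E-vinyl iodide.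

Step 11
Reactants: 7, methyl 4-[(2R,5S)-5-ethynyloxolan-2-yl]butanoate; 15, (1E,9E)-1-bromo-10-iododeca-1,9-diene (1.2 equiv)
Product: 16, Mutafuran C, methyl 4-[(2R,5S)-5-[(3E,11E)-12-bromododeca-3,11-dien-1-yn-1-yl]oxolan-2-yl]butanoate
Conditions: Pd(PPh3)4 (5 mol %), CuI (10 mol %), i-Pr2NH, THF (degassed), 0 °C → rt
Reagents that add atoms: none
Why: Sonogashira coupling; oxidative addition into the vinyl C–I bond is much faster than into C–Br at room temperature, alkene geometry is retained, and neither stereocentre is touched.

**Compound list**
1 | (S)-tetrahydrofurfuryl alcohol | OC[C@@H]1CCCO1 | starting material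
2 | (S)-2-(iodomethyl)oxolane | IC[C@@H]1CCCO1 | intermediate
3 | methyl acrylate | C=CC(=O)OC | starting material
4 | methyl 4-[(2R)-oxolan-2-yl]butanoate | COC(=O)CCC[C@@H]1CCCO1 | intermediate
5 | ethynyltriisopropylsilane (TIPS-protected acetylene) | C#C[Si](C(C)C)(C(C)C)C(C)C | starting material
6 | methyl 4-[(2R,5S)-5-[(triisopropylsilyl)ethynyl]oxolan-2-yl]butanoate | COC(=O)CCC[C@@H]1CC[C@@H](C#C[Si](C(C)C)(C(C)C)C(C)C)O1 | intermediate
7 | methyl 4-[(2R,5S)-5-ethynyloxolan-2-yl]butanoate | COC(=O)CCC[C@@H]1CC[C@@H](C#C)O1 | intermediate
8 | 1-octyne | CCCCCCC#C | starting material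
9 | formaldehyde (paraformaldehyde) | C=O | starting material
10 | non-2-yn-1-ol | CCCCCCC#CCO | intermediate
11 | non-8-yn-1-ol | C#CCCCCCCCO | intermediate
12 | (E)-9-bromonon-8-en-1-ol | Br/C=C/CCCCCCCO | intermediate
13 | (E)-9-bromonon-8-enal | Br/C=C/CCCCCCC=O | intermediate
14 | (E)-1-bromodec-1-en-9-yne | Br/C=C/CCCCCCC#C | intermediate
15 | (1E,9E)-1-bromo-10-iododeca-1,9-diene | Br/C=C/CCCCCC/C=C/I | intermediate
16 | Mutafuran C, methyl 4-[(2R,5S)-5-[(3E,11E)-12-bromododeca-3,11-dien-1-yn-1-yl]oxolan-2-yl]butanoate | COC(=O)CCC[C@@H]1CC[C@@H](C#C/C=C/CCCCCC/C=C/Br)O1 | target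

**Totals**
Total step count: 11 (steps 1–4 THF fragment, steps 5–10 side chain, step 11 coupling).
Longest linear sequence: 7 (steps 5–11).

**Three steps most likely to fail**
1. Step 3 (proposed new C–H alkynylation). Risks are C2 versus C5 site selectivity, insufficient trans selectivity, over-oxidation of the product and Glaser coupling. Fallback with known chemistry: build the ring instead of functionalising it. Co(II)-catalysed Mukaiyama aerobic oxidative cyclisation of methyl (5R)-5-hydroxynon-8-enoate (from (S)-1,2-epoxyhex-5-ene) is known to give 2,5-trans THF-methanols with high selectivity; Dess–Martin oxidation and Ohira–Bestmann homologation then give the same alkyne 7.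
2. Step 11 (Sonogashira). Risks are competing reaction at the vinyl bromide of the reagent or product, and alkyne homocoupling. Fallback: couple 7 with (E)-9-iodonon-8-en-1-ol (made from 11 by hydrozirconation/iodination), which carries no second halide, then Dess–Martin oxidation and Takai–Utimoto bromo-olefination (CHBr3, CrBr2) to install the (E)-vinyl bromide last.
3. Step 10 (hydrozirconation in the presence of a vinyl bromide). Risk is reduction or loss of the bromoalkene by excess Schwartz reagent. Fallback: skip the alkyne and convert aldehyde 13 directly into 15 by Takai iodo-olefination (CHI3, CrCl2, dioxane/THF), accepting a minor Z-isomer that would need to be separated.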